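**Retrosynthetic overview**

- The strategy rests on the bond shared by the two rings. In ring B (O1, C2, C3, C4) O1 sits on C8a beside the quaternary C8, and C4a joins the C4 ketone to the C5 enol carbon of ring A (C4a, C5, C6, C7, C8, C8a). C8a and C4a are therefore taken back to the two carbons of an ynone.
- Key disconnections: O1–C8a (hydroxyl onto the ynone, ring B first) and C4a–C5 (pyranone carbon onto an acylketene from a β-keto thioester, ring A second), both in one operation from an open-chain hydroxy ynone β-keto thioester.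
- The precursor is cut at C6–C7 (crossed Claisen with a desymmetrised 3-propylglutarate thioester), at C4–C4a (acetylide plus Evans syn-aldol aldehyde, carbinol oxidised to the ynone last) and at C8 (phase-transfer prenylation of an α-alkyl malonate, one ester then turned into the ethynyl group).
- The C10 side chain with its stereocentre comes from (R)-limonene oxide by ring cleavage, methylenation and iododecarboxylation. The acid is freed last from its 2-(trimethylsilyl)ethyl ester.

Key step: step 22

Assumption: the senses of the two reagent-controlled desymmetrisations (quinine alcoholysis in step 15, (S,S)-ammonium catalyst in step 7) are taken from the closest reported substrates and are not certain for these ones; should either prove opposite, quinidine or the (R,R)-catalyst is used with nothing else changed.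

Remark: anions made by simple deprotonation (acetylide, enolates, carboxylates) are counted as forms of their numbered parent compounds.

**Route**

Step 1
Reactants: 1 (4R)-limonene 1,2-oxide (cis/trans mixture)
Product: 3 (3R)-6-oxo-3-(prop-1-en-2-yl)heptanal, via trans-diol 2 (not isolated)
Conditions: H5IO6, THF/H2O, 0 °C → rt
Reagents that add atoms: water (O)
Why: Epoxide hydrolysis followed by periodate glycol cleavage opens the ring between C1 and C2, both epoxide isomers converge, and the stereocentre, β to the new aldehyde, is not touched.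

Step 2
Reactants: 3 (3R)-6-oxo-3-(prop-1-en-2-yl)heptanal
Product: 4 (3R)-6-oxo-3-(prop-1-en-2-yl)heptanoic acid
Conditions: NaClO2, NaH2PO4, 2-methyl-2-butene, t-BuOH/H2O, 0 °C → rt
Reagents that add atoms: sodium chlorite ([Na+].[O-]Cl=O)
Why: Pinnick oxidation converts the aldehyde to the acid without touching the methyl ketone, and the 2-methyl-2-butene scavenger keeps HOCl off the isopropenyl group.

Step 3
Reactants: 4 (3R)-6-oxo-3-(prop-1-en-2-yl)heptanoic acid
Product: 5 (3R)-6-methyl-3-(prop-1-en-2-yl)hept-6-enoic acid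
Conditions: Ph3PCH3Br (2.5 equiv), KOtBu (2.6 equiv), THF, 0 °C → rt; dilute HCl work-up
Reagents that add atoms: methyltriphenylphosphonium bromide (C[P+](c1ccccc1)(c1ccccc1)c1ccccc1.[Br-])
Why: Wittig methylenation of the methyl ketone, the carboxylate formed by the first equivalent of base being inert to the ylide.

Step 4
Reactants: 5 (3R)-6-methyl-3-(prop-1-en-2-yl)hept-6-enoic acid
Product: 7 (3S)-3-(iodomethyl)-2,6-dimethylhepta-1,6-diene, via Barton ester 6 (not isolated)
Conditions: N-hydroxypyridine-2-thione, DCC, CH2Cl2, 0 °C → rt, dark; then CHI3 (3 equiv), benzene, hν (tungsten lamp), rt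
Reagents that add atoms: iodoform (IC(I)I)
Why: Barton decarboxylative iodination, in which the primary radical should take iodine from excess CHI3 faster than it can cyclise onto the 1,1-disubstituted alkene, while the neighbouring stereocentre carries no bond that the radical can break.

Step 5
Reactants: 8 mono-tert-butyl malonate; 9 2,2-diphenylethanol
Product: 10 tert-butyl 2,2-diphenylethyl malonate
Conditions: EDC·HCl, DMAP (catalytic), CH2Cl2, 0 °C → rt
Reagents that add atoms: none
Why: Carbodiimide (Steglich) esterification of a malonic half-ester with a primary alcohol.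

Step 6
Reactants: 10 tert-butyl 2,2-diphenylethyl malonate (1.5 equiv); 7 (3S)-3-(iodomethyl)-2,6-dimethylhepta-1,6-diene
Product: 11 tert-butyl 2,2-diphenylethyl 2-[(2R)-5-methyl-2-(prop-1-en-2-yl)hex-5-en-1-yl]malonate (both epimers at the malonate carbon)
Conditions: NaH, THF/DMF, 0 → 55 °C
Reagents that add atoms: none
Why: Malonic ester alkylation (SN2) by a primary iodide, with excess malonate to suppress dialkylation and no bond to the stereocentre of 7 involved.

Step 7
Reactants: 11 tert-butyl 2,2-diphenylethyl 2-[(2R)-5-methyl-2-(prop-1-en-2-yl)hex-5-en-1-yl]malonate; 12 prenyl bromide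
Product: 13 1-tert-butyl 3-(2,2-diphenylethyl) (2R)-2-(3-methylbut-2-en-1-yl)-2-[(2R)-5-methyl-2-(prop-1-en-2-yl)hex-5-en-1-yl]malonate
Conditions: (S,S)-3,4,5-trifluorophenyl-NAS bromide (N-spiro bis-binaphthyl ammonium bromide, 5 mol%), 50% aq KOH, toluene, −40 °C
Reagents that add atoms: none
Why: Phase-transfer alkylation of an α-alkyl tert-butyl malonate, in which the chiral ammonium ion pair shields one face of the enolate so that prenyl bromide should enter to give the (2R) quaternary centre under catalyst control.

Step 8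
Reactants: 13 quaternary mixed malonate
Product: 14 tert-butyl (2R,4R)-2-(hydroxymethyl)-7-methyl-2-(3-methylbut-2-en-1-yl)-4-(prop-1-en-2-yl)oct-7-enoate
Conditions: LiBH4, MeOH (2 equiv), THF, 0 °C → rt
Reagents that add atoms: none
Why: Chemoselective ester reduction, LiBH4 taking the primary alkyl ester and leaving the tert-butyl ester, at a quaternary centre that has no acidic hydrogen.

Step 9
Reactants: 14 hydroxy ester
Product: 15 tert-butyl (2R,4R)-2-formyl-7-methyl-2-(3-methylbut-2-en-1-yl)-4-(prop-1-en-2-yl)oct-7-enoate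
Conditions: Dess–Martin periodinane, CH2Cl2, 0 °C → rt
Reagents that add atoms: none
Why: Dess–Martin oxidation of a neopentyl primary alcohol to an aldehyde that cannot enolise.

Step 10
Reactants: 15 formyl ester
Product: 16 tert-butyl (2R,4R)-2-ethynyl-7-methyl-2-(3-methylbut-2-en-1-yl)-4-(prop-1-en-2-yl)oct-7-enoate
Conditions: dimethyl (1-diazo-2-oxopropyl)phosphonate, K2CO3, MeOH, 0 °C → rt
Reagents that add atoms: dimethyl (1-diazo-2-oxopropyl)phosphonate (CC(=O)C(=[N+]=[N-])P(=O)(OC)OC)
Why: Ohira–Bestmann (Seyferth–Gilbert) homologation of a non-enolisable aldehyde to the terminal alkyne, the tert-butyl ester resisting methoxide.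

Step 11
Reactants: 17 (S)-4-benzyl-3-propionyloxazolidin-2-one; 18 acetaldehyde
Product: 19 (S)-4-benzyl-3-[(2S,3R)-3-hydroxy-2-methylbutanoyl]oxazolidin-2-one
Conditions: Bu2BOTf, i-Pr2NEt, CH2Cl2, −78 → 0 °C; then pH 7 buffer, MeOH, H2O2, 0 °C
Reagents that add atoms: none
Why: Evans boron aldol, in which the Z-boron enolate adds to acetaldehyde through a Zimmerman–Traxler chair on the face left open by the benzyl group and gives the syn (2S,3R) adduct.

Step 12
Reactants: 19 Evans syn-aldol adduct
Product: 20 (2S,3R)-3-hydroxy-N-methoxy-N,2-dimethylbutanamide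
Conditions: MeNHOMe·HCl, AlMe3, CH2Cl2, −20 → 0 °C; aq potassium sodium tartrate
Reagents that add atoms: N,O-dimethylhydroxylamine hydrochloride (CNOC.Cl)
Why: Aluminium amide transamination of the β-hydroxy imide to the Weinreb amide, assisted by the free hydroxyl and without epimerisation at C2.

Step 13
Reactants: 20 hydroxy Weinreb amide
Product: 21 (2S,3R)-3-[(tert-butyldimethylsilyl)oxy]-N-methoxy-N,2-dimethylbutanamide
Conditions: TBSOTf, 2,6-lutidine, CH2Cl2, −78 → 0 °C
Reagents that add atoms: tert-butyldimethylsilyl triflate (CC(C)(C)[Si](C)(C)OS(=O)(=O)C(F)(F)F)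
Why: Silylation of a secondary alcohol.

Step 14
Reactants: 21 silyl ether Weinreb amide
Product: 22 (2S,3R)-3-[(tert-butyldimethylsilyl)oxy]-2-methylbutanal
Conditions: i-Bu2AlH, THF, −78 °C; aq potassium sodium tartrate; used at once
Reagents that add atoms: none
Why: Reduction of a Weinreb amide to the aldehyde through the chelated tetrahedral intermediate, which prevents over-reduction, the aldehyde being used directly so that its α-centre does not epimerise.

Step 15
Reactants: 23 3-propylglutaric anhydride; 24 2-(trimethylsilyl)ethanol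
Product: 25 (3R)-3-{2-oxo-2-[2-(trimethylsilyl)ethoxy]ethyl}hexanoic acid
Conditions: quinine (1.1 equiv), toluene, −40 °C; dilute HCl wash (quinine recovered)
Reagents that add atoms: none
Why: Quinine-mediated alcoholysis of a prochiral 3-substituted glutaric anhydride (desymmetrisation), in which the alkaloid directs the alcohol to one of the two enantiotopic carbonyls and so sets the (3R) centre.

Step 16
Reactants: 25 hemiester acid; 26 benzyl mercaptan
Product: 27 2-(trimethylsilyl)ethyl (3S)-3-[2-(benzylsulfanyl)-2-oxoethyl]hexanoate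
Conditions: EDC·HCl, DMAP (catalytic), CH2Cl2, 0 °C → rt
Reagents that add atoms: none
Why: Carbodiimide thioesterification of the free acid, the stereocentre being β to both carbonyls and unable to epimerise.

Step 17
Reactants: 16 ethynyl tert-butyl ester; 22 (2S,3R)-3-[(tert-butyldimethylsilyl)oxy]-2-methylbutanal
Product: 29 tert-butyl (2R,4R)-2-[(4S,5R)-3,5-bis(tert-butyldimethylsilyloxy)-4-methylhex-1-yn-1-yl]-7-methyl-2-(3-methylbut-2-en-1-yl)-4-(prop-1-en-2-yl)oct-7-enoate (both epimers at the propargylic carbon), via lithium alkoxide 28 (not isolated)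
Conditions: LiN(i-Pr)2, THF, −78 °C; then 22; then TBSOTf, −78 → 0 °C
Reagents that add atoms: tert-butyldimethylsilyl triflate (CC(C)(C)[Si](C)(C)OS(=O)(=O)C(F)(F)F)
Why: Addition of the lithium acetylide of 16 (the ester has no α-hydrogen) to the aldehyde and silylation of the alkoxide in the same flask, the new carbinol centre being formed as a mixture that is removed by the oxidation in step 21.

Step 18
Reactants: 29 bis-silyl ether tert-butyl ester
Product: 31 (2R,4R)-2-[(4S,5R)-3,5-bis(tert-butyldimethylsilyloxy)-4-methylhex-1-yn-1-yl]-7-methyl-2-(3-methylbut-2-en-1-yl)-4-(prop-1-en-2-yl)oct-7-enoic acid, via trimethylsilyl ester 30 (not isolated)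
Conditions: TMSOTf, 2,6-lutidine, CH2Cl2, 0 °C; then pH 4 aqueous buffer
Reagents that add atoms: none
Why: Silyl triflate cleavage of a tert-butyl ester with loss of isobutene under buffered conditions that spare the TBS ethers and the three alkenes, carried out while the molecule holds no ketone that could be enolised.

Step 19
Reactants: 31 alkynyl acid; 27 thioester (2.2 equiv)
Product: 33 bis-TBS β-keto thioester (27 acylated at its thioester α-carbon by the acyl group of 31; epimers at that carbon and at the propargylic carbon), via acid chloride 32 (not isolated)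
Conditions: 31, 1-chloro-N,N,2-trimethylprop-1-en-1-amine, CH2Cl2, 0 °C → rt; separately 27, LiN(SiMe3)2 (2.1 equiv), THF, −78 °C; acid chloride solution added, −78 → −40 °C; AcOH quench
Reagents that add atoms: none
Why: Crossed Claisen condensation, the lithium enolate of the thioester (formed selectively because its α-hydrogens are more acidic than those of the ester) being C-acylated by an acid chloride that has no α-hydrogen and was made under neutral conditions, while the new dicarbonyl carbon becomes sp2 in step 22.

Step 20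
Reactants: 33 bis-TBS β-keto thioester
Product: 34 diol β-keto thioester (propargylic alcohol and C2 alcohol free)
Conditions: HF·pyridine, pyridine, THF, 0 °C → rt
Reagents that add atoms: none
Why: Fluoride cleavage of both secondary TBS ethers with buffered HF·pyridine, which should leave the 2-(trimethylsilyl)ethyl ester and the thioester intact.

Step 21
Reactants: 34 diol β-keto thioester
Product: 35 hydroxy ynone β-keto thioester (key-step precursor)
Conditions: activated MnO2 (excess), CH2Cl2, rt
Reagents that add atoms: none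
Why: MnO2 oxidises the propargylic alcohol selectively and leaves the saturated secondary alcohol, so the ynone appears under neutral conditions and the adjacent stereocentre is kept.

Step 22
Reactants: 35 hydroxy ynone β-keto thioester
Product: 38 2-(trimethylsilyl)ethyl ester of the target, via dihydropyranone 36 (not isolated), via acylketene 37 (not isolated)
Conditions: Ph3PAuNTf2 (5 mol%), CH2Cl2, rt, until 35 is consumed; then AgOCOCF3 (1.5 equiv), 2,6-di-tert-butylpyridine (1.5 equiv), rt → 35 °C, dark
Reagents that add atoms: none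
Why: Proposed new method: Ph3PAuNTf2 (monovalent gold) activates the ynone so that the C2 hydroxyl adds to C8a, the β-carbon, in a 6-endo-dig closure of ring B with retention at C2, and protodeauration gives dihydropyranone 36, whose C4a is the nucleophilic α-carbon of a vinylogous ester; AgOCOCF3 (monovalent silver) then removes benzylthiolate from the β-keto thioester to give acylketene 37, C4a attacks the ketene carbon C5 in a six-membered closure of ring A (exo with respect to the ketene C=O), and loss of the C4a proton with enolisation gives 38. The closest known reactions are the gold-catalysed 6-endo cyclisation of β-hydroxy ynones to 2,3-dihydro-4-pyranones and the silver-promoted release of acylketenes from β-keto thioesters with capture by heteroatom nucleophiles, and capture by a pyranone carbon in the same flask is the untested part. No stereocentre is formed, and C2 and C3 pass through unchanged because nothing present can enolise the C4 ketone (the hindered pyridine only takes up CF3CO2H). The step needs 6-endo rather than 5-exo attack and hydroxyl attack ahead of enyne cycloisomerisation with the prenyl and isopropenyl groups, and the polarisation of the ynone, which makes C8a the only electrophilic alkyne carbon, together with the six-membered transition state available to the hydroxyl, should secure both. It needs C-acylation at C4a, which ring size secures (six-membered through C4a, eight-membered through the C4 oxygen), and it needs the gold stage to be finished before silver is added so that the free hydroxyl never meets the acylketene. The alkyne fixes O1 on C8a beside the quaternary carbon, a regiochemical point that a triketone cyclodehydration would leave open.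

Step 23
Reactants: 38 2-(trimethylsilyl)ethyl ester of the target
Product: 39 CNP0294320.1 (target acid)
Conditions: Bu4NF (3 equiv), THF, 0 °C → rt; then cold dilute HCl
Reagents that add atoms: none
Why: Fluoride-induced β-elimination of the 2-(trimethylsilyl)ethyl ester, the substrate being deprotonated first at its acidic enol, which should protect C3 and the pyranone ring against base.

**Compound list**

1 | (4R)-limonene 1,2-oxide, cis/trans mixture | CC12CC[C@H](CC1O2)C(C)=C | starting material
2 | (4R)-1-methyl-4-(prop-1-en-2-yl)cyclohexane-1,2-diol (trans-diol) | CC1(O)CC[C@H](CC1O)C(C)=C | intermediate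
3 | (3R)-6-oxo-3-(prop-1-en-2-yl)heptanal | CC(=O)CC[C@H](CC=O)C(C)=C | intermediate
4 | (3R)-6-oxo-3-(prop-1-en-2-yl)heptanoic acid | CC(=O)CC[C@H](CC(=O)O)C(C)=C | intermediate
5 | (3R)-6-methyl-3-(prop-1-en-2-yl)hept-6-enoic acid | C=C(C)CC[C@H](CC(=O)O)C(C)=C | intermediate
6 | Barton ester of 5 (2-thioxopyridin-1(2H)-yl ester) | C=C(C)CC[C@H](CC(=O)On1ccccc1=S)C(C)=C | intermediate
7 | (3S)-3-(iodomethyl)-2,6-dimethylhepta-1,6-diene | C=C(C)CC[C@H](CI)C(C)=C | intermediate
8 | mono-tert-butyl malonate | CC(C)(C)OC(=O)CC(=O)O | starting material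
9 | 2,2-diphenylethanol | OCC(c1ccccc1)c1ccccc1 | starting material
10 | tert-butyl 2,2-diphenylethyl malonate | CC(C)(C)OC(=O)CC(=O)OCC(c1ccccc1)c1ccccc1 | intermediate
11 | tert-butyl 2,2-diphenylethyl 2-[(2R)-5-methyl-2-(prop-1-en-2-yl)hex-5-en-1-yl]malonate | C=C(C)CC[C@H](CC(C(=O)OC(C)(C)C)C(=O)OCC(c1ccccc1)c1ccccc1)C(C)=C | intermediate
12 | prenyl bromide | CC(C)=CCBr | starting material
13 | 1-tert-butyl 3-(2,2-diphenylethyl) (2R)-2-(3-methylbut-2-en-1-yl)-2-[(2R)-5-methyl-2-(prop-1-en-2-yl)hex-5-en-1-yl]malonate | C=C(C)CC[C@H](C[C@](CC=C(C)C)(C(=O)OCC(c1ccccc1)c1ccccc1)C(=O)OC(C)(C)C)C(C)=C | intermediate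
14 | tert-butyl (2R,4R)-2-(hydroxymethyl)-7-methyl-2-(3-methylbut-2-en-1-yl)-4-(prop-1-en-2-yl)oct-7-enoate | C=C(C)CC[C@H](C[C@](CC=C(C)C)(CO)C(=O)OC(C)(C)C)C(C)=C | intermediate
15 | tert-butyl (2R,4R)-2-formyl-7-methyl-2-(3-methylbut-2-en-1-yl)-4-(prop-1-en-2-yl)oct-7-enoate | C=C(C)CC[C@H](C[C@](CC=C(C)C)(C=O)C(=O)OC(C)(C)C)C(C)=C | intermediate
16 | tert-butyl (2R,4R)-2-ethynyl-7-methyl-2-(3-methylbut-2-en-1-yl)-4-(prop-1-en-2-yl)oct-7-enoate | C=C(C)CC[C@H](C[C@](CC=C(C)C)(C#C)C(=O)OC(C)(C)C)C(C)=C | intermediate
17 | (S)-4-benzyl-3-propionyloxazolidin-2-one | CCC(=O)N1[C@@H](Cc2ccccc2)COC1=O | starting material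
18 | acetaldehyde | CC=O | starting material
19 | (S)-4-benzyl-3-[(2S,3R)-3-hydroxy-2-methylbutanoyl]oxazolidin-2-one | C[C@@H](O)[C@H](C)C(=O)N1[C@@H](Cc2ccccc2)COC1=O | intermediate
20 | (2S,3R)-3-hydroxy-N-methoxy-N,2-dimethylbutanamide | C[C@@H](O)[C@H](C)C(=O)N(C)OC | intermediate
21 | (2S,3R)-3-[(tert-butyldimethylsilyl)oxy]-N-methoxy-N,2-dimethylbutanamide | C[C@@H](O[Si](C)(C)C(C)(C)C)[C@H](C)C(=O)N(C)OC | intermediate
22 | (2S,3R)-3-[(tert-butyldimethylsilyl)oxy]-2-methylbutanal | C[C@@H](O[Si](C)(C)C(C)(C)C)[C@H](C)C=O | intermediate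
23 | 3-propylglutaric anhydride | CCCC1CC(=O)OC(=O)C1 | starting material
24 | 2-(trimethylsilyl)ethanol | C[Si](C)(C)CCO | starting material
25 | (3R)-3-{2-oxo-2-[2-(trimethylsilyl)ethoxy]ethyl}hexanoic acid | OC(=O)C[C@@H](CCC)CC(=O)OCC[Si](C)(C)C | intermediate
26 | benzyl mercaptan | SCc1ccccc1 | starting material
27 | 2-(trimethylsilyl)ethyl (3S)-3-[2-(benzylsulfanyl)-2-oxoethyl]hexanoate | O=C(SCc1ccccc1)C[C@@H](CCC)CC(=O)OCC[Si](C)(C)C | intermediate
28 | lithium alkoxide of the propargylic alcohol from 16 and 22 (epimers at the carbinol carbon) | C=C(C)CC[C@H](C[C@](CC=C(C)C)(C#CC(O[Li])[C@@H](C)[C@@H](C)O[Si](C)(C)C(C)(C)C)C(=O)OC(C)(C)C)C(C)=C | intermediate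
29 | tert-butyl (2R,4R)-2-[(4S,5R)-3,5-bis(tert-butyldimethylsilyloxy)-4-methylhex-1-yn-1-yl]-7-methyl-2-(3-methylbut-2-en-1-yl)-4-(prop-1-en-2-yl)oct-7-enoate | C=C(C)CC[C@H](C[C@](CC=C(C)C)(C#CC(O[Si](C)(C)C(C)(C)C)[C@@H](C)[C@@H](C)O[Si](C)(C)C(C)(C)C)C(=O)OC(C)(C)C)C(C)=C | intermediate
30 | trimethylsilyl ester of acid 31 | C=C(C)CC[C@H](C[C@](CC=C(C)C)(C#CC(O[Si](C)(C)C(C)(C)C)[C@@H](C)[C@@H](C)O[Si](C)(C)C(C)(C)C)C(=O)O[Si](C)(C)C)C(C)=C | intermediate
31 | (2R,4R)-2-[(4S,5R)-3,5-bis(tert-butyldimethylsilyloxy)-4-methylhex-1-yn-1-yl]-7-methyl-2-(3-methylbut-2-en-1-yl)-4-(prop-1-en-2-yl)oct-7-enoic acid | C=C(C)CC[C@H](C[C@](CC=C(C)C)(C#CC(O[Si](C)(C)C(C)(C)C)[C@@H](C)[C@@H](C)O[Si](C)(C)C(C)(C)C)C(=O)O)C(C)=C | intermediate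
32 | acid chloride of 31 | C=C(C)CC[C@H](C[C@](CC=C(C)C)(C#CC(O[Si](C)(C)C(C)(C)C)[C@@H](C)[C@@H](C)O[Si](C)(C)C(C)(C)C)C(=O)Cl)C(C)=C | intermediate
33 | bis-TBS β-keto thioester (S-benzyl thioester, C6 carrying the (3S)-hexanoate side chain, C7 ketone on the quaternary carbon) | C=C(C)CC[C@H](C[C@](CC=C(C)C)(C#CC(O[Si](C)(C)C(C)(C)C)[C@@H](C)[C@@H](C)O[Si](C)(C)C(C)(C)C)C(=O)C(C(=O)SCc1ccccc1)[C@@H](CCC)CC(=O)OCC[Si](C)(C)C)C(C)=C | intermediate
34 | diol β-keto thioester (propargylic and C2 hydroxyls free) | C=C(C)CC[C@H](C[C@](CC=C(C)C)(C#CC(O)[C@@H](C)[C@@H](C)O)C(=O)C(C(=O)SCc1ccccc1)[C@@H](CCC)CC(=O)OCC[Si](C)(C)C)C(C)=C | intermediate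
35 | hydroxy ynone β-keto thioester (key-step precursor) | C=C(C)CC[C@H](C[C@](CC=C(C)C)(C#CC(=O)[C@@H](C)[C@@H](C)O)C(=O)C(C(=O)SCc1ccccc1)[C@@H](CCC)CC(=O)OCC[Si](C)(C)C)C(=C)C | intermediate
36 | (2R,3S)-2,3-dimethyl-2,3-dihydro-4H-pyran-4-one carrying the quaternary carbon at C6 of the pyranone (ring B closed, thioester intact) | C=C(C)CC[C@H](C[C@](CC=C(C)C)(C1=CC(=O)[C@@H](C)[C@@H](C)O1)C(=O)C(C(=O)SCc1ccccc1)[C@@H](CCC)CC(=O)OCC[Si](C)(C)C)C(C)=C | intermediate
37 | acylketene from 36 (C5 ketene carbon, C7 ketone) | C=C(C)CC[C@H](C[C@](CC=C(C)C)(C1=CC(=O)[C@@H](C)[C@@H](C)O1)C(=O)C(=C=O)[C@@H](CCC)CC(=O)OCC[Si](C)(C)C)C(C)=C | intermediate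
38 | 2-(trimethylsilyl)ethyl ester of the target | C=C(C)CC[C@H](C[C@@]1(CC=C(C)C)C(=O)C([C@@H](CCC)CC(=O)OCC[Si](C)(C)C)=C(O)C2=C1O[C@H](C)[C@H](C)C2=O)C(=C)C | intermediate
39 | CNP0294320.1 | C=C(C)CC[C@H](C[C@@]1(CC=C(C)C)C(=O)C([C@@H](CCC)CC(=O)O)=C(O)C2=C1O[C@H](C)[C@H](C)C2=O)C(=C)C | target

**Step count and risks**

Total step count: 23. Longest linear sequence: 16 (steps 1–4, 6–10, 17–23).

Steps most likely to fail:

1. Step 22 (Proposed new method). What may go wrong:
   - The gold stage may lose chemoselectivity. The isopropenyl alkene or the thioester carbonyl oxygen can add to the gold-activated ynone at C8a in place of the hydroxyl.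
   - In the silver stage the pyranone carbon C4a may be too weak a nucleophile to capture the acylketene, which would then dimerise or be hydrolysed.

   Fallback from 35 to 38, reversing the order of ring closure with known reactions. Diethylamine (1.05 equiv, CH2Cl2, 0 °C) adds to the ynone at C8a (conjugate addition of a secondary amine to an ynone) and should give the diethylamino enaminone F1. Its carbon C4a is far more nucleophilic than that of a pyranone, and treatment with AgOCOCF3 should bring about C-acylation of the enaminone by the β-keto thioester, closing ring A to the ring A vinylogous amide F2. Warming F2 with pyridinium p-toluenesulfonate in toluene should let the C2 hydroxyl displace diethylamine at C8a by addition–elimination. This closes ring B with O1 still fixed on C8a and returns to 38.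

2. Step 7. What may go wrong: poor facial selectivity or low conversion in the phase-transfer prenylation, because the α-substituent is bulky, β-branched and itself chiral (matched or mismatched with the catalyst).

   Fallback from 11 to 14 without asymmetric induction. NaH and prenyl bromide in THF/DMF should give 13 together with its epimer at the quaternary carbon, the (2S)-malonate F3. LiBH4 reduction of the mixture gives 14 and the epimeric hydroxy ester F4. These are diastereomers because of the fixed centre from limonene and are separated by chromatography, after which 14 continues in step 9.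

3. Step 19. What may go wrong: slow C-acylation at the α-quaternary acid chloride, so that O-acylation or decay of the thioester enolate through ketene formation takes over.

   Fallback from 29 to 33, replacing the acylation by an aldol addition and an oxidation. LiAlH4 (Et2O, 0 °C) reduces the tert-butyl ester of 29 to the neopentyl alcohol F5. Dess–Martin periodinane gives the aldehyde F6. The lithium enolate of 27 (LiN(SiMe3)2, THF, −78 °C) adds to this aldehyde to give the β-hydroxy thioester F7. A second Dess–Martin oxidation gives 33.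

Further compounds
F1 | step 22 | diethylamino enaminone from 35 (Et2N on C8a, C8a=C4a, C4 ketone, alkene geometry immaterial) | C=C(C)CC[C@H](C[C@](CC=C(C)C)(C(=CC(=O)[C@@H](C)[C@@H](C)O)N(CC)CC)C(=O)C(C(=O)SCc1ccccc1)[C@@H](CCC)CC(=O)OCC[Si](C)(C)C)C(C)=C
F2 | step 22 | ring A vinylogous amide (C4a bonded to C5, Et2N on C8a, C2 hydroxyl free) | C=C(C)CC[C@H](C[C@@]1(CC=C(C)C)C(=O)C([C@@H](CCC)CC(=O)OCC[Si](C)(C)C)=C(O)C(C(=O)[C@@H](C)[C@@H](C)O)=C1N(CC)CC)C(C)=C
F3 | step 7 | (2S)-epimer of malonate 13 | C=C(C)CC[C@H](C[C@@](CC=C(C)C)(C(=O)OCC(c1ccccc1)c1ccccc1)C(=O)OC(C)(C)C)C(C)=C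
F4 | step 7 | tert-butyl (2S,4R)-2-(hydroxymethyl)-7-methyl-2-(3-methylbut-2-en-1-yl)-4-(prop-1-en-2-yl)oct-7-enoate | C=C(C)CC[C@H](C[C@@](CC=C(C)C)(CO)C(=O)OC(C)(C)C)C(C)=C
F5 | step 19 | neopentyl alcohol from 29 (CH2OH in place of the tert-butyl ester) | C=C(C)CC[C@H](C[C@](CC=C(C)C)(C#CC(O[Si](C)(C)C(C)(C)C)[C@@H](C)[C@@H](C)O[Si](C)(C)C(C)(C)C)CO)C(C)=C
F6 | step 19 | aldehyde from F5 | C=C(C)CC[C@H](C[C@](CC=C(C)C)(C#CC(O[Si](C)(C)C(C)(C)C)[C@@H](C)[C@@H](C)O[Si](C)(C)C(C)(C)C)C=O)C(C)=C
F7 | step 19 | β-hydroxy thioester (aldol adduct of 27 and F6) | C=C(C)CC[C@H](C[C@](CC=C(C)C)(C#CC(O[Si](C)(C)C(C)(C)C)[C@@H](C)[C@@H](C)O[Si](C)(C)C(C)(C)C)C(O)C(C(=O)SCc1ccccc1)[C@@H](CCC)CC(=O)OCC[Si](C)(C)C)C(C)=C
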